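- A small charge of J sits in a closed, stirred flask under gas E. E dissolves as G, G adds to J to give J.G, and J.G can hold a further J as J.J.G. I follow one molecule through each fork.

all flasks: E 0.17 mM (held); time 30 s

| charge | J |
|---|---|
| ash | 1.5 mM |
| elm | 5.0 mM |
| cedar | 15 mM |

* [J.G] (only what is free in solution) at the end for ash, elm, cedar, in this order
* the course of these numbers from the first flask to the last (hardly changes / rises all the way / falls all the way / falls, then rises / rises, then falls)

- in percentages every species weighs as the J in it: one J.J.G counts as two
- for J.G the J.J.G is counted in
- at the start none of G is dissolved
- in an amount of J.G, one J.J.G counts as one J.G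
- the concentration of J.G that is asked is that of its free form alone
- "hardly changes" means that all values lie within two and a half points (for a concentration: within two and a half percent of the largest)
- run time (ash): 30 s

- First fork: a dissolved G either reacts with J or returns to the gas. Its loss to J is pseudo-first-order, with a rate constant of k4 times the concentration of J, so its chance of reacting is that constant over the sum of itself and 0.59 s⁻¹. This chance is 0.289 in ash and 0.803 in cedar, higher in cedar.
- With no G dissolved, gas enters at 0.100 mM s⁻¹. Taking J at its charge and G as steady, I reckon that 30 s makes 0.870 mM of J.G in ash, 1.73 mM in elm and 2.42 mM in cedar.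
- Second fork: each J.G is either free or tied up as J.J.G, and the balance is kept fast. The holding ratio, meaning tied J.G per free J.G, is 420 M⁻¹ times the concentration of J; at the charge of ash it is 0.630. The free share of J.G is one over one plus this ratio.
- Multiplying the two forks, I get 0.534 mM of free J.G in ash, 0.559 mM in elm and 0.331 mM in cedar. Scoring each possible course by how far my three figures bear it out, I get rises, then falls. The first fork gains with J while the second loses, and by cedar my figure stands lower than in elm. Consumed J will make my holding ratios too high.
- The forecast gives 0.48 mM, 0.68 mM and 0.41 mM, with the course rises, then falls. Its ground is “More J also pushes more J.G into J.J.G”. Its figures differ from mine, with cedar higher than my reckoning, but the course is the same.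
- The simulation gives 0.481 mM, 0.675 mM and 0.415 mM, with the course rises, then falls.

    G + J.G → G.J.G (k1 = 5.7 M⁻¹ s⁻¹)
    E ⇌ G, rate k2*(csat - [G]) (k2 = 0.59 s⁻¹, csat = 0.17 mM)
    J + J.G ⇌ J.J.G, settled at all times (K3 = 420 M⁻¹)
    J + G → J.G (k4 = 160 M⁻¹ s⁻¹)

- At the J left at the end, 48.1% of the charge in ash and 72.1% in cedar, the holding ratio gives a free share of 0.767 in ash and 0.180 in cedar. The tying up of J.G as J.J.G, together with the reading at 30 s, is part of what gives the row its course. Without the tying up, free J.G in ash stands at 0.664 mM instead of 0.481 mM.

(All constants are invented; what happens was integrated by code.)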